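All runs were computed for substances that don't exist.

I began from amounts: how much of each reagent went in, and where it went.

| flask | substrate | first nucleophile | solid second nucleophile | capture agent | remark | time |
|---|---|---|---|---|---|---|
| teal | 20 mM | 28 mM | 40 mM | 40 mM | run made earlier |  |
| red | 80 mM | 28 mM | 40 mM | 40 mM | run made earlier |  |
| violet | 40 mM | 28 mM | 40 mM | 20 mM | run made earlier |  |
| flask | 40 mM | 28.0 mM | 40.0 mM | 40.0 mM |  | 40 min |

| run | time / min | target / % |
|---|---|---|
| teal | 3.00 | 71.9 |
| teal | 10.0 | 98.2 |
| teal | 15.0 | 98.8 |
| teal | 25.0 | 97.9 |
| teal | 40.0 | 97.8 |
| teal | 50.0 | 98.1 |
| red | 8.00 | 34.6 |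
| red | 15.0 | 34.3 |
| red | 25.0 | 34.7 |
| red | 30.0 | 35.5 |
| red | 40.0 | 35.3 |
| red | 50.0 | 34.3 |
| violet | 10.0 | 69.2 |
| violet | 20.0 | 69.5 |
| violet | 30.0 | 68.3 |
| violet | 40.0 | 70.5 |
| violet | 50.0 | 69.8 |

(readings scatter by 0.5 percentage points)

- the analysis behind the earlier runs scatters by 0.5 percentage points, standard deviation
- at the start none of the solid second nucleophile is in solution

- amount of target at 40 min, in percent of the substrate charged
- the change that raises the amount of target at 40 min, in percent of the substrate charged most ("none" if none brings more than 2 percentage points) (north-east / north / south / none)
- amount of target at 40 min, in percent of the substrate charged, after north-east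

- north-east: doubling the dissolution coefficient of the solid second nucleophile, all else as stated
- north: doubling the amount of first nucleophile, all else as stated
- south: doubling the solubility of the solid second nucleophile, all else as stated

1. Credit. I kept the account in first nucleophile, since in the flask c(first nucleophile) = 28.0 mM stood below c(substrate) = 40 mM, which makes it the limiting reagent if each target takes one of it.

2. Debits. The red plateau averaged 27.8 mM of target, against 28 mM charged. The violet run, which differed from red in its substrate as well as in having half the capture agent, averaged 27.8 mM on its plateau, and I read that as the same debit.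

3. Time. Red and violet read flat from their first points, at 8.00 min and 10.0 min, so I placed the flask at 40 min, later than both, on its plateau.

4. Closing. I divided the smaller charge by the substrate charge and called this the ledger ceiling, which gave 70.0% for the flask, and I committed to that number.

5. Changes. North-east and south leave both charges as they stand, so I kept 70.0% after north-east, whereas north lifts the ceiling to 100%, so I chose north.

The forecast gave 69.7%, within 68.5% to 71%, then 69.8% after north-east and north as the best change, holding that “that reagent is the stoichiometric limit”.

The flask gave 70.0% at 40 min and 70.0% after north-east, and north was best, worth 29 percentage points. Of the first nucleophile, 0% of its charge was left at 40.0 min. The other side of the books closed as well: the 30.0% of substrate beyond the ceiling stood as 14.9% other capture product, 10.2% trapped intermediate and 4.97% open intermediate, together 30.1%.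

    open intermediate + capture agent → trapped intermediate (k = 0.450 L mol⁻¹ min⁻¹)
    substrate → open intermediate (k = 0.570 min⁻¹)
    solid second nucleophile ⇌ second nucleophile, rate k3*(cs3 - [second nucleophile]) while solid is left; crystals form when [second nucleophile] > cs3 (solubility = 28.0 mM, k = 0.00950 min⁻¹)
    second nucleophile + open intermediate → other capture product (k = 14.0 L mol⁻¹ min⁻¹)
    first nucleophile + open intermediate → target (k = 110 L mol⁻¹ min⁻¹)

For the neighbour charged with 160 mM of substrate and the same first nucleophile, the ceiling scaled to 17.5%. That flask gave 17.5% of target at 40 min.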